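**Retrosynthetic overview**
- Target ⇐ its hexa-allyl precursor (five aryl allyl ethers, one allyl ester) by a single global Pd(0) deallylation.
- Hexa-allyl precursor ⇐ (E)-cinnamate C=C by a one-pot Meldrum's acid acylation / Knoevenagel–Doebner condensation of triallyl (R)-danshensu with an aldehyde that already carries the aryl enol ether.
- That aldehyde ⇐ the key vinyl C–O bond, made by a new phosphine-catalysed α-selective addition of 4-allyloxy-3-hydroxybenzaldehyde across a methyl 3-arylpropiolate (Z-selective).
- Propiolate and phenol ⇐ 3,4-dihydroxybenzaldehyde (bis-allylation, Corey–Fuchs, methoxycarbonylation; and selective 4-O-allylation).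
- No ring is formed; all three benzene rings are bought.

Assumption: sodium danshensu is bought as the single (R)-enantiomer and supplies the only stereocentre.

**Route**

Step 1
Reactants: 1 3,4-dihydroxybenzaldehyde
Product: 2 3,4-bis(allyloxy)benzaldehyde
Conditions: allyl bromide (2.5 eq), K2CO3 (3 eq), DMF, 60 °C
Reagents that add atoms: allyl bromide C=CCBr
Why: Williamson ether synthesis; carbonate in DMF deprotonates both phenols and each phenoxide is alkylated by the reactive allylic bromide.

Step 2
Reactants: 2 3,4-bis(allyloxy)benzaldehyde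
Product: 3 1,2-bis(allyloxy)-4-(2,2-dibromovinyl)benzene
Conditions: CBr4 (2 eq), PPh3 (2 eq), Zn dust (2 eq), CH2Cl2, rt; then 2, rt
Reagents that add atoms: carbon tetrabromide BrC(Br)(Br)Br
Why: Corey–Fuchs (Ramirez) dibromo-olefination with preformed Ph3P=CBr2 (Zn variant) is a neutral Wittig reaction that leaves aryl allyl ethers untouched.

Step 3
Reactants: 3 1,2-bis(allyloxy)-4-(2,2-dibromovinyl)benzene
Product: 5 methyl 3-[3,4-bis(allyloxy)phenyl]prop-2-ynoate, via lithium acetylide 4 (not isolated)
Conditions: n-BuLi (2.1 eq), THF, −78 °C; then ClCO2Me (1.5 eq), −78 → 0 °C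
Reagents that add atoms: methyl chloroformate COC(=O)Cl
Why: Second stage of the Corey–Fuchs sequence (Br/Li exchange, Fritsch–Buttenberg–Wiechell rearrangement, deprotonation) gives the lithium acetylide, which is C-acylated by the chloroformate at −78 °C, where allyl aryl ethers are inert to BuLi.

Step 4
Reactants: 1 3,4-dihydroxybenzaldehyde
Product: 6 4-(allyloxy)-3-hydroxybenzaldehyde
Conditions: allyl bromide (1.05 eq), NaHCO3 (1.5 eq), NaI (cat.), DMF, 40 °C
Reagents that add atoms: allyl bromide C=CCBr
Why: Regioselective Williamson etherification; only the more acidic 4-OH (para to the formyl group) is deprotonated by bicarbonate, so the 3-OH stays free.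

Step 5
Reactants: 5 methyl 3-[3,4-bis(allyloxy)phenyl]prop-2-ynoate; 6 4-(allyloxy)-3-hydroxybenzaldehyde (1.3 eq)
Product: 7 methyl (Z)-2-[2-(allyloxy)-5-formylphenoxy]-3-[3,4-bis(allyloxy)phenyl]acrylate
Conditions: P(4-MeOC6H4)3 (20 mol%), PhMe, 100 °C, no added base
Reagents that add atoms: none
Why: Proposed new method: phosphine-catalysed α-selective ("umpolung") hydro-aryloxylation of an internal, electron-rich 3-arylpropiolate by a phenol. The phosphine adds to the aryl-bearing β-carbon, and the resulting vinyl anion is protonated by phenol 6 to give a β-phosphonio-cinnamate/phenoxide ion pair. The phenoxide then attacks the carbon β to P+ (the ester α-carbon) to give an aryl-stabilised ylide, and a 1,2-proton shift followed by E1cB loss of the phosphine releases the α-aryloxy-cinnamate with no co-product. Reversible phosphine addition to the product funnels it to the more stable Z isomer (aryl anti to CO2Me), and the absence of free base suppresses the competing β-oxa-Michael addition. The closest known reaction type is the phosphine-catalysed α-addition of N–H pronucleophiles (phthalimide, sulfonamides) to alkynoates lacking γ-hydrogens; no stereocentre is formed.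

Step 6
Reactants: 8 sodium (R)-3-(3,4-dihydroxyphenyl)-2-hydroxypropanoate (sodium danshensu)
Product: 9 allyl (R)-3-[3,4-bis(allyloxy)phenyl]-2-hydroxypropanoate
Conditions: allyl bromide (3.5 eq), K2CO3 (2.5 eq), DMF, rt
Reagents that add atoms: allyl bromide C=CCBr
Why: Carboxylate O-alkylation plus Williamson etherification of both phenols; the secondary alcohol is not deprotonated by carbonate, and no bond to the (R)-stereocentre is touched at rt, so the chiral-pool configuration is retained.

Step 7
Reactants: 9 allyl (R)-3-[3,4-bis(allyloxy)phenyl]-2-hydroxypropanoate; 10 Meldrum's acid; 7 methyl (Z)-2-[2-(allyloxy)-5-formylphenoxy]-3-[3,4-bis(allyloxy)phenyl]acrylate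
Product: 12 hexa-allyl precursor of the target (full name in the compound list), via malonic half-ester 11 (not isolated)
Conditions: 9 (1.2 eq), 10 (1.2 eq), PhMe, 100 °C, 4 h; then 7 (1.0 eq), pyridine, piperidine (0.2 eq), 45 °C
Reagents that add atoms: none
Why: Alcoholysis of Meldrum's acid gives the malonic half-ester, whose Knoevenagel–Doebner condensation with the aldehyde and decarboxylation gives the (E)-cinnamate under thermodynamic control; the weak amine bases do not epimerise the α-acyloxy ester stereocentre.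

Step 8
Reactants: 12 hexa-allyl precursor of the target
Product: 13 (R)-3-(3,4-dihydroxyphenyl)-2-{[(E)-3-{3-[((Z)-1-(3,4-dihydroxyphenyl)-3-methoxy-3-oxoprop-1-en-2-yl)oxy]-4-hydroxyphenyl}acryloyl]oxy}propanoic acid (target)
Conditions: Pd(PPh3)4 (10 mol%), morpholine (12 eq), degassed THF, rt; 1 M HCl work-up, C18 chromatography
Reagents that add atoms: none
Why: Tsuji–Trost deallylation; Pd(0) ionises the five aryl allyl ethers and the allyl ester to π-allyl complexes that morpholine traps, leaving the methyl ester, aryl enol ether, cinnamate ester, both C=C geometries and the stereocentre untouched.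

**Compound list**
1 | 3,4-dihydroxybenzaldehyde | O=Cc1ccc(O)c(O)c1 | starting material
2 | 3,4-bis(allyloxy)benzaldehyde | O=Cc1ccc(OCC=C)c(OCC=C)c1 | intermediate
3 | 1,2-bis(allyloxy)-4-(2,2-dibromovinyl)benzene | BrC(Br)=Cc1ccc(OCC=C)c(OCC=C)c1 | intermediate
4 | lithium [3,4-bis(allyloxy)phenyl]acetylide | [Li]C#Cc1ccc(OCC=C)c(OCC=C)c1 | intermediate
5 | methyl 3-[3,4-bis(allyloxy)phenyl]prop-2-ynoate | COC(=O)C#Cc1ccc(OCC=C)c(OCC=C)c1 | intermediate
6 | 4-(allyloxy)-3-hydroxybenzaldehyde | O=Cc1ccc(OCC=C)c(O)c1 | intermediate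
7 | methyl (Z)-2-[2-(allyloxy)-5-formylphenoxy]-3-[3,4-bis(allyloxy)phenyl]acrylate | COC(=O)/C(=C/c1ccc(OCC=C)c(OCC=C)c1)Oc1cc(C=O)ccc1OCC=C | intermediate
8 | sodium (R)-3-(3,4-dihydroxyphenyl)-2-hydroxypropanoate (sodium danshensu) | O[C@H](Cc1ccc(O)c(O)c1)C(=O)[O-].[Na+] | starting material
9 | allyl (R)-3-[3,4-bis(allyloxy)phenyl]-2-hydroxypropanoate | O[C@H](Cc1ccc(OCC=C)c(OCC=C)c1)C(=O)OCC=C | intermediate
10 | Meldrum's acid (2,2-dimethyl-1,3-dioxane-4,6-dione) | CC1(C)OC(=O)CC(=O)O1 | starting material
11 | 3-{[(R)-1-(allyloxy)-3-[3,4-bis(allyloxy)phenyl]-1-oxopropan-2-yl]oxy}-3-oxopropanoic acid | OC(=O)CC(=O)O[C@H](Cc1ccc(OCC=C)c(OCC=C)c1)C(=O)OCC=C | intermediate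
12 | allyl (R)-2-{[(E)-3-{4-(allyloxy)-3-[((Z)-1-[3,4-bis(allyloxy)phenyl]-3-methoxy-3-oxoprop-1-en-2-yl)oxy]phenyl}acryloyl]oxy}-3-[3,4-bis(allyloxy)phenyl]propanoate | COC(=O)/C(=C/c1ccc(OCC=C)c(OCC=C)c1)Oc1cc(/C=C/C(=O)O[C@H](Cc2ccc(OCC=C)c(OCC=C)c2)C(=O)OCC=C)ccc1OCC=C | intermediate
13 | (R)-3-(3,4-dihydroxyphenyl)-2-{[(E)-3-{3-[((Z)-1-(3,4-dihydroxyphenyl)-3-methoxy-3-oxoprop-1-en-2-yl)oxy]-4-hydroxyphenyl}acryloyl]oxy}propanoic acid | COC(=O)/C(=C/c1ccc(O)c(O)c1)Oc1cc(/C=C/C(=O)O[C@H](Cc2ccc(O)c(O)c2)C(=O)O)ccc1O | target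

**Step count and risks**

Total step count: 8 (step 7 is a one-pot, two-stage operation). Longest linear sequence: 6 steps (steps 1, 2, 3, 5, 7, 8; 1 → 2 → 3 → 5 → 7 → 12 → 13).

Steps most likely to fail:

Step 5 (the proposed new α-addition; risks are β-oxa-Michael regiochemistry, a sluggish electron-rich ynoate, or interference by the aldehyde). The fallback uses the known carbenoid O–H insertion / Horner–Wadsworth–Emmons route to aryl enol ethers, moved to after the cinnamate is built so that no free aldehyde sits beside the phosphonate carbanion. It sets out from phenol 6 together with 9 and 10. The one-pot procedure of step 7 is run with 6 in place of 7 (through 11) to give allyl (R)-2-{[(E)-3-(4-allyloxy-3-hydroxyphenyl)acryloyl]oxy}-3-[3,4-bis(allyloxy)phenyl]propanoate F1. Rh2(OAc)4 (1 mol%) and trimethyl diazophosphonoacetate in toluene at 80 °C then insert the carbenoid into the phenolic O–H to give the aryloxy-phosphonoacetate F2 (a mixture of epimers at the phosphorus-bearing carbon, which is destroyed in the next operation). A Masamune–Roush olefination (LiCl, DBU, MeCN, rt) with aldehyde 2 gives 12 directly, Z-major, with the minor E isomer removed by chromatography. The fallback comes back to the route at 12, so steps 2, 3 and 5 are bypassed.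

Step 7 (incomplete acylation of the hindered secondary alcohol, or partial epimerisation during the amine-mediated condensation). The fallback separates C=C formation from ester formation. It sets out from aldehyde 7: a Knoevenagel–Doebner reaction with malonic acid (pyridine, cat. piperidine, 80 °C) gives (E)-3-{4-(allyloxy)-3-[((Z)-1-[3,4-bis(allyloxy)phenyl]-3-methoxy-3-oxoprop-1-en-2-yl)oxy]phenyl}acrylic acid F3. Steglich esterification of F3 with alcohol 9 (DCC, cat. DMAP, CH2Cl2, 0 °C → rt) returns to the route at 12. The alcohol stereocentre is never activated in this sequence.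

Step 8 (six-fold deallylation on an oxidation-prone polyphenol; possible incomplete cleavage or amine adducts). The fallback avoids π-allyl chemistry and amines. It sets out from 12: isomerisation with H2-activated [Ir(cod)(PMePh2)2]PF6 (5 mol%) in THF at rt converts every allyl group into a prop-1-enyl group, giving the hexa(prop-1-enyl) isomer of 12 F4 (E/Z mixture at the propenyl groups). Mild acid hydrolysis of these enol ethers and the enol ester (0.5 M HCl, acetone–water, 40 °C) returns to the route at 13. The ester-deactivated aryl enol ether of the target is not hydrolysed under these conditions.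

**Further compounds**
F1 | step 5 | allyl (R)-2-{[(E)-3-(4-allyloxy-3-hydroxyphenyl)acryloyl]oxy}-3-[3,4-bis(allyloxy)phenyl]propanoate | Oc1cc(/C=C/C(=O)O[C@H](Cc2ccc(OCC=C)c(OCC=C)c2)C(=O)OCC=C)ccc1OCC=C
F2 | step 5 | allyl (R)-2-{[(E)-3-{4-(allyloxy)-3-[1-(dimethoxyphosphoryl)-2-methoxy-2-oxoethoxy]phenyl}acryloyl]oxy}-3-[3,4-bis(allyloxy)phenyl]propanoate (epimers at the P-bearing carbon) | COC(=O)C(Oc1cc(/C=C/C(=O)O[C@H](Cc2ccc(OCC=C)c(OCC=C)c2)C(=O)OCC=C)ccc1OCC=C)P(=O)(OC)OC
F3 | step 7 | (E)-3-{4-(allyloxy)-3-[((Z)-1-[3,4-bis(allyloxy)phenyl]-3-methoxy-3-oxoprop-1-en-2-yl)oxy]phenyl}acrylic acid | COC(=O)/C(=C/c1ccc(OCC=C)c(OCC=C)c1)Oc1cc(/C=C/C(=O)O)ccc1OCC=C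
F4 | step 8 | hexa(prop-1-enyl) isomer of 12 (all six allyl groups isomerised, E/Z mixture at the propenyl groups) | COC(=O)/C(=C/c1ccc(OC=CC)c(OC=CC)c1)Oc1cc(/C=C/C(=O)O[C@H](Cc2ccc(OC=CC)c(OC=CC)c2)C(=O)OC=CC)ccc1OC=CC
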